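**Plan**

1. Labels: the seven-membered ring holds C5 (sp3 CH), C10 (aryl-bearing alkene carbon) and C11 (alkene CH). Ring B is b1 (on C11), b2, b3, b4, b5 (furan O), b6 (on C5). Ring C is c1 (on C5), c2, c3, c4, c5 (furan O), c6 (on C10). Cα is the OCH(aryl) carbon of the ring B dihydrofuran; Cβ and Cγ are OCH(aryl) and CH(3,5-dioxyphenyl) of the ring C dihydrofuran. Ring B carries C11, C5 and oxygen on the adjacent carbons b1, b6 and b5, so b1/b6 can come from an aryne polarised by the b5 oxygen.
2. Retrosynthetic cuts, in order: Cβ–O/Cβ–Cγ and Cα–O/Cα–C5 (two [4+1] annulations at o-quinone methides); Cγ–aryl and c4–Cγ (Grignard addition, ortho-formylation); the C10=C11 π bond (back to a C11 acid); b1–C11 and b6–C5 (aryne insertion into an indanone β-ketoester); the indanone C(=O)–CH bond (Dieckmann); c6–C10 (Pechmann).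
3. Forward: ring C with C10/C11 is built as a 4-arylcoumarin from phloroglucinol (its lactone oxygen is the c5 oxygen), then opened and closed to the 3-arylindanone β-ketoester. 3,5-Dimethoxybenzyne enlarges the five-membered ring to the seven-membered ring, and decarboxylative desaturation gives C10=C11.
4. The ring B dihydrofuran is closed next (C5 ketone, carbinol, sulfone, o-quinone methide plus ylide). c4 is then formylated and arylated, the ring C dihydrofuran is closed the same way, and BBr3 frees the seven phenols.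
5. Stereochemistry: C10/C11 from the key step are racemic and are erased. Cα (S) and Cβ (R) are set by antipodal C2-symmetric 2,5-dimethylthiolanium 4-methoxybenzylides; C5 (S) and Cγ (R) follow from the trans course of each annulation. The second annulation converts any minor enantiomer into a separable diastereomer.

Key step: step 11

Assumption: the ylide-face preference of the 2,5-dimethylthiolanium 4-methoxybenzylides in the annulation is taken to be the one they show in aldehyde epoxidation, which puts the (2S,5S) salt at ring B and the (2R,5R) salt at ring C; if a model annulation shows the opposite sense, the two salts change places.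

**Route**

Step 1
Reactants: 1 3,5-dimethoxyphenol
Product: 2 2-bromo-3,5-dimethoxyphenol
Conditions: NBS, i-Pr2NH (10 mol %), CH2Cl2, 0 °C
Reagents that add atoms: N-bromosuccinimide, O=C1CCC(=O)N1Br
Why: Amine-mediated ortho-bromination of a phenol (electrophilic aromatic substitution directed by the hydrogen-bonded N-bromoamine) should place bromine beside the hydroxyl; any para isomer is removed by chromatography.

Step 2
Reactants: 2 2-bromo-3,5-dimethoxyphenol
Product: 3 (2-bromo-3,5-dimethoxyphenoxy)trimethylsilane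
Conditions: HMDS, THF, 70 °C; evaporate, use crude
Reagents that add atoms: hexamethyldisilazane, C[Si](C)(C)N[Si](C)(C)C
Why: O-Silylation of a phenol by HMDS with loss of ammonia sets up the silyl transfer of the next step.

Step 3
Reactants: 3 (2-bromo-3,5-dimethoxyphenoxy)trimethylsilane
Product: 6 3,5-dimethoxy-2-(trimethylsilyl)phenyl trifluoromethanesulfonate, via (2-lithio-3,5-dimethoxyphenoxy)trimethylsilane 4 (not isolated), via lithium 3,5-dimethoxy-2-(trimethylsilyl)phenoxide 5 (not isolated)
Conditions: n-BuLi, THF, −78 °C; then Tf2O, −78 → 0 °C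
Reagents that add atoms: trifluoromethanesulfonic anhydride, O=S(=O)(OS(=O)(=O)C(F)(F)F)C(F)(F)F
Why: Bromine–lithium exchange, 1,3 O→C silyl shift (retro-Brook rearrangement) and triflation of the resulting phenoxide is the standard entry to ortho-silylaryl triflates.

Step 4
Reactants: 7 phloroglucinol; 8 ethyl 3-(4-methoxyphenyl)-3-oxopropanoate
Product: 9 5,7-dihydroxy-4-(4-methoxyphenyl)-2H-chromen-2-one
Conditions: CF3CO2H, 75 °C
Reagents that add atoms: none
Why: Pechmann condensation; the threefold symmetry of phloroglucinol allows only one regioisomer, and the lactone oxygen becomes the c5 oxygen, distinct from the other two.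

Step 5
Reactants: 9 5,7-dihydroxy-4-(4-methoxyphenyl)-2H-chromen-2-one
Product: 10 5-hydroxy-7-methoxy-4-(4-methoxyphenyl)-2H-chromen-2-one
Conditions: MeI (1.05 equiv), K2CO3 (1.1 equiv), acetone, rt
Reagents that add atoms: iodomethane, CI
Why: Williamson etherification with one equivalent of weak base should go to the 7-hydroxyl, which is the more acidic (para-type conjugation to the lactone) and is not shielded by the peri 4-aryl group as the 5-hydroxyl is.

Step 6
Reactants: 10 5-hydroxy-7-methoxy-4-(4-methoxyphenyl)-2H-chromen-2-one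
Product: 11 7-methoxy-4-(4-methoxyphenyl)-2-oxo-2H-chromen-5-yl trifluoromethanesulfonate
Conditions: Tf2O, pyridine, CH2Cl2, 0 °C
Reagents that add atoms: trifluoromethanesulfonic anhydride, O=S(=O)(OS(=O)(=O)C(F)(F)F)C(F)(F)F
Why: Triflation of the remaining phenol turns the c1 oxygen into a leaving group for carbonylation.

Step 7
Reactants: 11 7-methoxy-4-(4-methoxyphenyl)-2-oxo-2H-chromen-5-yl trifluoromethanesulfonate
Product: 12 methyl 7-methoxy-4-(4-methoxyphenyl)-2-oxo-2H-chromene-5-carboxylate
Conditions: CO (1 atm), Pd(OAc)2 (5 mol %), dppp (5 mol %), Et3N, MeOH/DMF, 70 °C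
Reagents that add atoms: carbon monoxide, [C-]#[O+]; methanol, CO
Why: Palladium-catalysed methoxycarbonylation of an aryl triflate (oxidative addition to zerovalent palladium, CO insertion, methanolysis) installs the future C5 carbon on c1.

Step 8
Reactants: 12 methyl 7-methoxy-4-(4-methoxyphenyl)-2-oxo-2H-chromene-5-carboxylate
Product: 14 methyl 3-hydroxy-5-methoxy-2-[3-methoxy-1-(4-methoxyphenyl)-3-oxopropyl]benzoate (racemic), via methyl 7-methoxy-4-(4-methoxyphenyl)-2-oxochromane-5-carboxylate 13 (not isolated)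
Conditions: Mg turnings, MeOH, 0 °C → rt; aq. NH4Cl
Reagents that add atoms: methanol, CO
Why: Dissolving-metal conjugate reduction of the coumarin C3=C4 bond by Mg/MeOH is followed by methoxide opening of the lactone, freeing the c5 phenol; the new C10 centre is racemic and is erased later.

Step 9
Reactants: 14 methyl 3-hydroxy-5-methoxy-2-[3-methoxy-1-(4-methoxyphenyl)-3-oxopropyl]benzoate
Product: 15 methyl 3-(benzyloxy)-5-methoxy-2-[3-methoxy-1-(4-methoxyphenyl)-3-oxopropyl]benzoate (racemic)
Conditions: BnBr, K2CO3, DMF/MeOH (10:1), rt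
Reagents that add atoms: benzyl bromide, BrCc1ccccc1
Why: Williamson benzylation of the phenoxide; the methanol co-solvent re-opens any relactonised material, so both forms converge on the benzyl ether.

Step 10
Reactants: 15 methyl 3-(benzyloxy)-5-methoxy-2-[3-methoxy-1-(4-methoxyphenyl)-3-oxopropyl]benzoate
Product: 16 methyl 4-(benzyloxy)-6-methoxy-3-(4-methoxyphenyl)-1-oxo-2,3-dihydro-1H-indene-2-carboxylate (racemic)
Conditions: KOt-Bu (2.2 equiv), THF, 0 °C → rt; aq. HCl
Reagents that add atoms: none
Why: Dieckmann condensation; the only enolisable ester attacks the benzoate (5-exo-trig) and the stable β-ketoester enolate drives the equilibrium.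

Step 11
Reactants: 16 methyl 4-(benzyloxy)-6-methoxy-3-(4-methoxyphenyl)-1-oxo-2,3-dihydro-1H-indene-2-carboxylate; 6 3,5-dimethoxy-2-(trimethylsilyl)phenyl trifluoromethanesulfonate
Product: 18 methyl 9-(benzyloxy)-2,4,7-trimethoxy-10-(4-methoxyphenyl)-5-oxo-10,11-dihydro-5H-dibenzo[a,d][7]annulene-11-carboxylate (racemic), via 3,5-dimethoxybenzyne 17 (not isolated)
Conditions: CsF (2.5 equiv), 6 (1.3 equiv), MeCN, 80 °C
Reagents that add atoms: none
Why: Fluoride removes the silyl group and triflate leaves to give aryne 17; the enolate carbon of 16 adds to the aryne carbon remote from the flanking methoxy group (b1), and the aryl anion left at b6 beside that C–O bond closes 4-exo-trig onto the indanone ketone to a benzocyclobutenoxide, which fragments across the old ketone-to-α-carbon bond. The closest known reaction type is the acyl-alkylation of arynes by cyclic β-ketoesters, an insertion into a C–C σ bond that gives benzannulated medium rings. The seven-membered ring therefore arises by two-carbon enlargement of the five-membered ring (forming b1–C11 and b6–C5) and not by direct cyclisation. No stereocentre of the target is set: C10 and C11 form without control and both are removed when the alkene is made. The step needs aryne regioselectivity and C- over O-arylation; the methoxy group beside the triple bond secures the first by sending the nucleophile to the distal carbon, and the soft β-ketoester enolate secures the second. The ketone thus lands on C5 next to the b5 methoxy group, the one ether that can later be cleaved selectively by chelation, and the ester lands on C11.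

Step 12
Reactants: 18 methyl 9-(benzyloxy)-2,4,7-trimethoxy-10-(4-methoxyphenyl)-5-oxo-10,11-dihydro-5H-dibenzo[a,d][7]annulene-11-carboxylate
Product: 19 9-(benzyloxy)-2,4,7-trimethoxy-10-(4-methoxyphenyl)-5-oxo-10,11-dihydro-5H-dibenzo[a,d][7]annulene-11-carboxylic acid (racemic)
Conditions: LiOH·H2O, THF/MeOH/H2O, 50 °C; aq. HCl
Reagents that add atoms: lithium hydroxide, [Li+].[OH-]
Why: Saponification of the methyl ester; the diaryl ketone cannot enolise and epimerisation at C11 does not matter.

Step 13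
Reactants: 19 9-(benzyloxy)-2,4,7-trimethoxy-10-(4-methoxyphenyl)-5-oxo-10,11-dihydro-5H-dibenzo[a,d][7]annulene-11-carboxylic acid
Product: 20 9-(benzyloxy)-2,4,7-trimethoxy-10-(4-methoxyphenyl)-5H-dibenzo[a,d][7]annulen-5-one
Conditions: 9-mesityl-10-methylacridinium tetrafluoroborate (5 mol %), Co(dmgH)2(py)Cl (5 mol %), K3PO4 (20 mol %), MeCN/H2O, 450 nm LED, rt, degassed
Reagents that add atoms: none
Why: Dehydrogenative decarboxylation by acridinium photoredox/cobaloxime dual catalysis: the carboxylate is oxidised, CO2 leaves to give the benzylic C11 radical, and the cobaloxime removes the doubly benzylic C10 hydrogen, giving the conjugated C10=C11 alkene and H2 and erasing both racemic centres.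

Step 14
Reactants: 20 9-(benzyloxy)-2,4,7-trimethoxy-10-(4-methoxyphenyl)-5H-dibenzo[a,d][7]annulen-5-one
Product: 21 4,9-dihydroxy-2,7-dimethoxy-10-(4-methoxyphenyl)-5H-dibenzo[a,d][7]annulen-5-one
Conditions: BCl3 (6 equiv), pentamethylbenzene (3 equiv), CH2Cl2, −78 → 0 °C; MeOH, then H2O
Reagents that add atoms: none
Why: BCl3 cleaves the benzyl ether (cation trapped by pentamethylbenzene) and, through chelation to the C5 ketone, only the methyl ether peri to it on b5; the other aryl methyl ethers should survive at or below 0 °C.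

Step 15
Reactants: 21 4,9-dihydroxy-2,7-dimethoxy-10-(4-methoxyphenyl)-5H-dibenzo[a,d][7]annulen-5-one
Product: 23 2,7-dimethoxy-10-(4-methoxyphenyl)-5-(4-methylbenzenesulfonyl)-5H-dibenzo[a,d][7]annulene-4,9-diol (racemic), via C5 carbinol 22 (not isolated)
Conditions: NaBH4, THF/MeOH, 0 °C; then sodium 4-methylbenzenesulfinate, HCO2H, H2O, rt
Reagents that add atoms: sodium 4-methylbenzenesulfinate, [Na+].[O-]S(=O)c1ccc(C)cc1
Why: Hydride reduction of the diaryl ketone (kept cold to avoid over-reduction through the quinone methide) is followed by acid ionisation of the doubly benzylic carbinol and capture of the cation at sulfur (SN1), giving the base-labile o-quinone methide precursor; C5 is racemic here and becomes planar again in step 19.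

Step 16
Reactants: 24 (2R,5R)-hexane-2,5-diol
Product: 25 (2R,5R)-hexane-2,5-diyl dimethanesulfonate
Conditions: MsCl, Et3N, CH2Cl2, −20 → 0 °C
Reagents that add atoms: methanesulfonyl chloride, CS(=O)(=O)Cl
Why: Mesylation of both secondary alcohols proceeds with retention at carbon.

Step 17
Reactants: 25 (2R,5R)-hexane-2,5-diyl dimethanesulfonate
Product: 26 (2S,5S)-2,5-dimethylthiolane
Conditions: Na2S·9H2O, DMSO, rt → 40 °C; pentane extraction, distillation
Reagents that add atoms: sodium sulfide, [Na+].[Na+].[S-2]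
Why: Two SN2 displacements by sulfide (the second 5-exo-tet) invert both centres and give the C2-symmetric trans thiolane.

Step 18
Reactants: 26 (2S,5S)-2,5-dimethylthiolane; 27 4-methoxybenzyl bromide
Product: 28 (2S,5S)-1-(4-methoxybenzyl)-2,5-dimethylthiolan-1-ium tetrafluoroborate
Conditions: NaBF4, CH2Cl2/H2O, rt
Reagents that add atoms: sodium tetrafluoroborate, [Na+].F[B-](F)(F)F
Why: S-Alkylation by the benzylic bromide with exchange to the non-nucleophilic counter-ion; the C2 symmetry makes both sulfur lone pairs equivalent, so a single sulfonium salt forms.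

Step 19
Reactants: 23 2,7-dimethoxy-10-(4-methoxyphenyl)-5-(4-methylbenzenesulfonyl)-5H-dibenzo[a,d][7]annulene-4,9-diol; 28 (2S,5S)-1-(4-methoxybenzyl)-2,5-dimethylthiolan-1-ium tetrafluoroborate
Product: 31 ring B dihydrofuran phenol (5S,αS; H-5/H-α trans; O-4 and C5 of the dibenzo[7]annulene bridged by CH(4-methoxyphenyl); 9-OH), via ring B o-quinone methide 29 (not isolated), via (2S,5S)-thiolanium 4-methoxybenzylide 30 (not isolated)
Conditions: Cs2CO3 (4 equiv), 28 (1.5 equiv), MeCN/CH2Cl2, −20 → 20 °C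
Reagents that add atoms: none
Why: Proposed new method: carbonate expels sulfinate from the b5 phenoxide of 23 to give o-quinone methide 29 and deprotonates 28 to ylide 30; the ylide carbon adds to C5 (re-aromatising ring B) and the phenoxide then displaces the sulfide by 5-exo-tet SN2 with inversion, so the chiral thiolane, by controlling which ylide face bonds, fixes Cα as S, and the anti betaine gives the trans ring and hence C5 as S; the closest known reaction types are the [4+1] annulation of o-quinone methides from 2-(1-sulfonylalkyl)phenols with stabilised sulfonium ylides and the asymmetric epoxidation and cyclopropanation by chiral benzylsulfonium ylides.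

Step 20
Reactants: 31 ring B dihydrofuran phenol (5S,αS)
Product: 32 c4-formyl phenol (5S,αS; CHO on c4 between the c3 methoxy group and the c5 hydroxyl)
Conditions: MgCl2 (anhydrous), Et3N, paraformaldehyde, MeCN, 80 °C; aq. citric acid
Reagents that add atoms: paraformaldehyde (formaldehyde source), C=O
Why: Magnesium-mediated ortho-formylation of a phenol (magnesium phenoxide plus formaldehyde, then hydride transfer to a second formaldehyde); c4 is the only free position ortho to the only free phenol, so the aldehyde is delivered regiospecifically.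

Step 21
Reactants: 32 c4-formyl phenol (5S,αS); 33 3,5-dimethoxyphenylmagnesium chloride (THF solution)
Product: 34 c4 (3,5-dimethoxyphenyl)carbinol phenol (5S,αS; both epimers at the carbinol carbon)
Conditions: 33 (3 equiv), THF, −20 → 0 °C; aq. NH4Cl
Reagents that add atoms: none
Why: Grignard addition to the salicylaldehyde after the first equivalent is consumed by the phenol; the carbinol centre forms unselectively and is erased in the quinone methide.

Step 22
Reactants: 34 c4 (3,5-dimethoxyphenyl)carbinol phenol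
Product: 35 c4 (3,5-dimethoxyphenyl)(4-methylbenzenesulfonyl)methyl phenol (5S,αS; both epimers at the sulfonyl carbon)
Conditions: sodium 4-methylbenzenesulfinate, HCO2H, CH2Cl2/H2O, rt
Reagents that add atoms: sodium 4-methylbenzenesulfinate, [Na+].[O-]S(=O)c1ccc(C)cc1
Why: SN1 substitution of the electron-rich o-hydroxybenzhydrol by sulfinate under mild acid gives the usual base-triggered o-quinone methide precursor; formic acid is too weak to damage the ring B dihydrofuran.

Step 23
Reactants: 36 (2S,5S)-hexane-2,5-diol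
Product: 37 (2S,5S)-hexane-2,5-diyl dimethanesulfonate
Conditions: MsCl, Et3N, CH2Cl2, −20 → 0 °C
Reagents that add atoms: methanesulfonyl chloride, CS(=O)(=O)Cl
Why: Mesylation with retention, as in step 16.

Step 24
Reactants: 37 (2S,5S)-hexane-2,5-diyl dimethanesulfonate
Product: 38 (2R,5R)-2,5-dimethylthiolane
Conditions: Na2S·9H2O, DMSO, rt → 40 °C; pentane extraction, distillation
Reagents that add atoms: sodium sulfide, [Na+].[Na+].[S-2]
Why: Double SN2 displacement with inversion at both centres, as in step 17.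

Step 25
Reactants: 38 (2R,5R)-2,5-dimethylthiolane; 27 4-methoxybenzyl bromide
Product: 39 (2R,5R)-1-(4-methoxybenzyl)-2,5-dimethylthiolan-1-ium tetrafluoroborate
Conditions: NaBF4, CH2Cl2/H2O, rt
Reagents that add atoms: sodium tetrafluoroborate, [Na+].F[B-](F)(F)F
Why: S-Alkylation and counter-ion exchange, as in step 18.

Step 26
Reactants: 35 c4 (3,5-dimethoxyphenyl)(4-methylbenzenesulfonyl)methyl phenol; 39 (2R,5R)-1-(4-methoxybenzyl)-2,5-dimethylthiolan-1-ium tetrafluoroborate
Product: 42 heptamethyl ether of the target (5S,αS,βR,γR; both dihydrofurans trans), via ring C o-quinone methide 40 (not isolated), via (2R,5R)-thiolanium 4-methoxybenzylide 41 (not isolated)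
Conditions: Cs2CO3 (3 equiv), 39 (1.5 equiv), MeCN/CH2Cl2, −20 → 20 °C
Reagents that add atoms: none
Why: Proposed new method: the c5 phenoxide expels sulfinate to give o-quinone methide 40, ylide 41 adds through its carbon to the methide carbon (Cγ) and the phenoxide closes by 5-exo-tet SN2 with inversion, so the antipodal thiolane sets Cβ as R and the trans course sets Cγ as R, independently of the remote ring B centres; the closest known reaction types are the [4+1] annulation of 2-(aryl(sulfonyl)methyl)phenol-derived o-quinone methides with stabilised sulfonium ylides and the asymmetric epoxidation and cyclopropanation by chiral benzylsulfonium ylides.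

Step 27
Reactants: 42 heptamethyl ether of the target
Product: 43 target heptaphenol (5S,αS,βR,γR)
Conditions: BBr3 (excess), CH2Cl2, −78 → 0 °C; MeOH, then aq. NaHCO3
Reagents that add atoms: none
Why: Lewis-acid cleavage of the seven aryl methyl ethers; should a benzylic C–O bond of a dihydrofuran ionise reversibly, it recloses to the more stable trans ring already present, so C5 and Cγ are untouched and Cα and Cβ are not scrambled.

**Compound list**

1 | 3,5-dimethoxyphenol | COc1cc(O)cc(OC)c1 | starting material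
2 | 2-bromo-3,5-dimethoxyphenol | COc1cc(O)c(Br)c(OC)c1 | intermediate
3 | (2-bromo-3,5-dimethoxyphenoxy)trimethylsilane | COc1cc(O[Si](C)(C)C)c(Br)c(OC)c1 | intermediate
4 | (2-lithio-3,5-dimethoxyphenoxy)trimethylsilane | [Li]c1c(OC)cc(OC)cc1O[Si](C)(C)C | intermediate (not isolated)
5 | lithium 3,5-dimethoxy-2-(trimethylsilyl)phenoxide | [Li+].[O-]c1cc(OC)cc(OC)c1[Si](C)(C)C | intermediate (not isolated)
6 | 3,5-dimethoxy-2-(trimethylsilyl)phenyl trifluoromethanesulfonate | COc1cc(OC)c([Si](C)(C)C)c(OS(=O)(=O)C(F)(F)F)c1 | intermediate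
7 | phloroglucinol (benzene-1,3,5-triol) | Oc1cc(O)cc(O)c1 | starting material
8 | ethyl 3-(4-methoxyphenyl)-3-oxopropanoate | CCOC(=O)CC(=O)c1ccc(OC)cc1 | starting material
9 | 5,7-dihydroxy-4-(4-methoxyphenyl)-2H-chromen-2-one | COc1ccc(cc1)-c1cc(=O)oc2cc(O)cc(O)c12 | intermediate
10 | 5-hydroxy-7-methoxy-4-(4-methoxyphenyl)-2H-chromen-2-one | COc1ccc(cc1)-c1cc(=O)oc2cc(OC)cc(O)c12 | intermediate
11 | 7-methoxy-4-(4-methoxyphenyl)-2-oxo-2H-chromen-5-yl trifluoromethanesulfonate | COc1ccc(cc1)-c1cc(=O)oc2cc(OC)cc(OS(=O)(=O)C(F)(F)F)c12 | intermediate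
12 | methyl 7-methoxy-4-(4-methoxyphenyl)-2-oxo-2H-chromene-5-carboxylate | COC(=O)c1cc(OC)cc2oc(=O)cc(-c3ccc(OC)cc3)c12 | intermediate
13 | methyl 7-methoxy-4-(4-methoxyphenyl)-2-oxochromane-5-carboxylate (racemic) | COC(=O)c1cc(OC)cc2OC(=O)CC(c3ccc(OC)cc3)c12 | intermediate (not isolated)
14 | methyl 3-hydroxy-5-methoxy-2-[3-methoxy-1-(4-methoxyphenyl)-3-oxopropyl]benzoate (racemic) | COC(=O)CC(c1ccc(OC)cc1)c1c(O)cc(OC)cc1C(=O)OC | intermediate
15 | methyl 3-(benzyloxy)-5-methoxy-2-[3-methoxy-1-(4-methoxyphenyl)-3-oxopropyl]benzoate (racemic) | COC(=O)CC(c1ccc(OC)cc1)c1c(OCc2ccccc2)cc(OC)cc1C(=O)OC | intermediate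
16 | methyl 4-(benzyloxy)-6-methoxy-3-(4-methoxyphenyl)-1-oxo-2,3-dihydro-1H-indene-2-carboxylate (racemic) | COC(=O)C1C(c2ccc(OC)cc2)c2c(OCc3ccccc3)cc(OC)cc2C1=O | intermediate
17 | 3,5-dimethoxybenzyne | COC1=CC(OC)=CC#C1 | intermediate (not isolated)
18 | methyl 9-(benzyloxy)-2,4,7-trimethoxy-10-(4-methoxyphenyl)-5-oxo-10,11-dihydro-5H-dibenzo[a,d][7]annulene-11-carboxylate (racemic) | COC(=O)C1C(c2ccc(OC)cc2)c2c(OCc3ccccc3)cc(OC)cc2C(=O)c2c(OC)cc(OC)cc21 | intermediate
19 | 9-(benzyloxy)-2,4,7-trimethoxy-10-(4-methoxyphenyl)-5-oxo-10,11-dihydro-5H-dibenzo[a,d][7]annulene-11-carboxylic acid (racemic) | OC(=O)C1C(c2ccc(OC)cc2)c2c(OCc3ccccc3)cc(OC)cc2C(=O)c2c(OC)cc(OC)cc21 | intermediate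
20 | 9-(benzyloxy)-2,4,7-trimethoxy-10-(4-methoxyphenyl)-5H-dibenzo[a,d][7]annulen-5-one | O=C1c2cc(OC)cc(OCc3ccccc3)c2C(c2ccc(OC)cc2)=Cc2cc(OC)cc(OC)c21 | intermediate
21 | 4,9-dihydroxy-2,7-dimethoxy-10-(4-methoxyphenyl)-5H-dibenzo[a,d][7]annulen-5-one | O=C1c2cc(OC)cc(O)c2C(c2ccc(OC)cc2)=Cc2cc(OC)cc(O)c21 | intermediate
22 | C5 carbinol: 2,7-dimethoxy-10-(4-methoxyphenyl)-5H-dibenzo[a,d][7]annulene-4,5,9-triol (racemic) | OC1c2cc(OC)cc(O)c2C(c2ccc(OC)cc2)=Cc2cc(OC)cc(O)c21 | intermediate (not isolated)
23 | 2,7-dimethoxy-10-(4-methoxyphenyl)-5-(4-methylbenzenesulfonyl)-5H-dibenzo[a,d][7]annulene-4,9-diol (racemic) | Cc1ccc(cc1)S(=O)(=O)C1c2cc(OC)cc(O)c2C(c2ccc(OC)cc2)=Cc2cc(OC)cc(O)c21 | intermediate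
24 | (2R,5R)-hexane-2,5-diol | C[C@@H](O)CC[C@@H](C)O | starting material
25 | (2R,5R)-hexane-2,5-diyl dimethanesulfonate | C[C@@H](OS(C)(=O)=O)CC[C@@H](C)OS(C)(=O)=O | intermediate
26 | (2S,5S)-2,5-dimethylthiolane | C[C@H]1CC[C@H](C)S1 | intermediate
27 | 4-methoxybenzyl bromide | COc1ccc(CBr)cc1 | starting material
28 | (2S,5S)-1-(4-methoxybenzyl)-2,5-dimethylthiolan-1-ium tetrafluoroborate | C[C@H]1CC[C@H](C)[S+]1Cc1ccc(OC)cc1.F[B-](F)(F)F | intermediate
29 | ring B o-quinone methide: 9-hydroxy-2,7-dimethoxy-10-(4-methoxyphenyl)-4H-dibenzo[a,d][7]annulen-4-one | O=C1C=C(OC)C=C2C=C(c3ccc(OC)cc3)c3c(O)cc(OC)cc3C=C12 | intermediate (not isolated)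
30 | (2S,5S)-2,5-dimethylthiolanium (4-methoxyphenyl)methylide | C[C@H]1CC[C@H](C)[S+]1[CH-]c1ccc(OC)cc1 | intermediate (not isolated)
31 | ring B dihydrofuran phenol: 5H-dibenzo[a,d][7]annulene with O-4 and C5 bridged by CH(4-methoxyphenyl) (Cα), 9-OH, 2,7-dimethoxy, 10-(4-methoxyphenyl); C5 S, Cα S, H-5/H-α trans | COc1ccc(C2=Cc3cc(OC)cc4c3[C@H](c3cc(OC)cc(O)c32)[C@@H](c2ccc(OC)cc2)O4)cc1 | intermediate
32 | c4-formyl phenol: 31 with CHO on c4 (between the c3 methoxy group and the c5 hydroxyl); C5 S, Cα S | COc1ccc(C2=Cc3cc(OC)cc4c3[C@H](c3cc(OC)c(C=O)c(O)c32)[C@@H](c2ccc(OC)cc2)O4)cc1 | intermediate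
33 | 3,5-dimethoxyphenylmagnesium chloride (THF solution) | COc1cc(OC)cc([Mg]Cl)c1 | starting material
34 | c4 carbinol: 31 with CH(OH)(3,5-dimethoxyphenyl) on c4; C5 S, Cα S, carbinol carbon both epimers | COc1ccc(C2=Cc3cc(OC)cc4c3[C@H](c3cc(OC)c(C(O)c5cc(OC)cc(OC)c5)c(O)c32)[C@@H](c2ccc(OC)cc2)O4)cc1 | intermediate
35 | c4 sulfone: 31 with CH(3,5-dimethoxyphenyl)(4-methylbenzenesulfonyl) on c4; C5 S, Cα S, sulfonyl carbon both epimers | COc1ccc(C2=Cc3cc(OC)cc4c3[C@H](c3cc(OC)c(C(c5cc(OC)cc(OC)c5)S(=O)(=O)c5ccc(C)cc5)c(O)c32)[C@@H](c2ccc(OC)cc2)O4)cc1 | intermediate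
36 | (2S,5S)-hexane-2,5-diol | C[C@H](O)CC[C@H](C)O | starting material
37 | (2S,5S)-hexane-2,5-diyl dimethanesulfonate | C[C@H](OS(C)(=O)=O)CC[C@H](C)OS(C)(=O)=O | intermediate
38 | (2R,5R)-2,5-dimethylthiolane | C[C@@H]1CC[C@@H](C)S1 | intermediate
39 | (2R,5R)-1-(4-methoxybenzyl)-2,5-dimethylthiolan-1-ium tetrafluoroborate | C[C@@H]1CC[C@@H](C)[S+]1Cc1ccc(OC)cc1.F[B-](F)(F)F | intermediate
40 | ring C o-quinone methide: c5 carbonyl, c4=CH(3,5-dimethoxyphenyl) exocyclic, ring B dihydrofuran intact; C5 S, Cα S | COc1ccc(C2=Cc3cc(OC)cc4c3[C@H](C3C=C(OC)C(=Cc5cc(OC)cc(OC)c5)C(=O)C=32)[C@@H](c2ccc(OC)cc2)O4)cc1 | intermediate (not isolated)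
41 | (2R,5R)-2,5-dimethylthiolanium (4-methoxyphenyl)methylide | C[C@@H]1CC[C@@H](C)[S+]1[CH-]c1ccc(OC)cc1 | intermediate (not isolated)
42 | heptamethyl ether of the target: both trans dihydrofurans in place; C5 S, Cα S, Cβ R, Cγ R | COc1ccc(C2=Cc3cc(OC)cc4c3[C@H](c3cc(OC)c5c(c32)O[C@@H](c2ccc(OC)cc2)[C@@H]5c2cc(OC)cc(OC)c2)[C@@H](c2ccc(OC)cc2)O4)cc1 | intermediate
43 | target heptaphenol; C5 S, Cα S, Cβ R, Cγ R | Oc1ccc(C2=Cc3cc(O)cc4c3[C@H](c3cc(O)c5c(c32)O[C@@H](c2ccc(O)cc2)[C@@H]5c2cc(O)cc(O)c2)[C@@H](c2ccc(O)cc2)O4)cc1 | target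

**Totals**

Total step count: 27.
Longest linear sequence: 18 steps (7 to 43 through steps 4–15, 19–22, 26 and 27).

**Steps most likely to fail**

1. Step 19. The benzylide may add reversibly to the tropylium-stabilised quinone methide, so that the sulfonium group no longer decides which ylide face bonds to C5, or the ylide may rearrange (Sommelet–Hauser) before it adds. The fallback uses donor/donor rhodium-carbene C–H insertion, sets out from 21 and returns at 31. Both phenols of 21 are alkylated with 4-methoxybenzyl chloride (K2CO3, DMF) to 4,9-bis[(4-methoxybenzyl)oxy]-2,7-dimethoxy-10-(4-methoxyphenyl)-5H-dibenzo[a,d][7]annulen-5-one F1. Hydrazine hydrate (AcOH, EtOH, reflux) converts the C5 ketone into the hydrazone F2, and MnO2 oxidises it to the 5-diazo compound F3. F3 is added to Rh2(S-PTAD)4 (its antipode if a model shows the other sense), so that the carbene inserts into the O–CH2 bond of the ether on C4 and gives the cis-fused ring B dihydrofuran 9-(4-methoxybenzyl) ether F4 with C5 fixed as S. CF3CO2H with pentamethylbenzene then removes the remaining 4-methoxybenzyl ether and epimerises Cα through the 4-methoxybenzylic cation to the trans ring, which is 31.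

2. Step 26. The ylide faces may be poorly discriminated at the crowded methide carbon flanked by the c3 methoxy group, or the phenoxide may be O-benzylated by the sulfonium salt before the ylide forms. The fallback again uses rhodium-carbene insertion, sets out from 34 and returns at 42. MnO2 oxidises the benzylic carbinol to the c4 (3,5-dimethoxybenzoyl) phenol F5, whose hydrogen-bonded hydroxyl keeps the di-ortho-substituted carbonyl planar and open to attack. Hydrazine hydrate gives the hydrazone F6, and 4-methoxybenzyl chloride/K2CO3 alkylates the phenol to the 4-methoxybenzyl ether hydrazone F7. MnO2 gives the diazo compound F8, and Rh2(R-PTAD)4 (or its antipode, chosen on a model) inserts the carbene into the O–CH2 bond to the cis ring C dihydrofuran heptamethyl ether F9 with Cγ as R. CF3CO2H epimerises Cβ to the trans ring, which is 42.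

3. Step 13. The benzophenone chromophore may be excited or photoreduced in competition with the catalyst, and back hydrogen transfer to the C11 radical may give the hydrodecarboxylated product and not the alkene. The fallback is a Barton decarboxylation followed by selenoxide elimination, sets out from 19 and returns at 20. DCC and 1-hydroxypyridine-2(1H)-thione give the Barton ester F10. Visible-light photolysis with PhSeSePh gives the C11 phenyl selenide F11. H2O2 oxidises it to the selenoxide F12, which syn-eliminates towards the only β-hydrogen (on C10) and gives 20.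

**Further compounds**

F1 | step 19 | 4,9-bis[(4-methoxybenzyl)oxy]-2,7-dimethoxy-10-(4-methoxyphenyl)-5H-dibenzo[a,d][7]annulen-5-one | O=C1c2cc(OC)cc(OCc3ccc(OC)cc3)c2C(c2ccc(OC)cc2)=Cc2cc(OC)cc(OCc3ccc(OC)cc3)c21
F2 | step 19 | hydrazone of F1 at C5 | NN=C1c2cc(OC)cc(OCc3ccc(OC)cc3)c2C(c2ccc(OC)cc2)=Cc2cc(OC)cc(OCc3ccc(OC)cc3)c21
F3 | step 19 | 5-diazo-4,9-bis[(4-methoxybenzyl)oxy]-2,7-dimethoxy-10-(4-methoxyphenyl)-5H-dibenzo[a,d][7]annulene | [N-]=[N+]=C1c2cc(OC)cc(OCc3ccc(OC)cc3)c2C(c2ccc(OC)cc2)=Cc2cc(OC)cc(OCc3ccc(OC)cc3)c21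
F4 | step 19 | cis-fused ring B dihydrofuran 9-(4-methoxybenzyl) ether (C5 S, Cα R) | COc1ccc(C2=Cc3cc(OC)cc4c3[C@H](c3cc(OC)cc(OCc5ccc(OC)cc5)c32)[C@H](c2ccc(OC)cc2)O4)cc1
F5 | step 26 | c4 (3,5-dimethoxybenzoyl) phenol (C5 S, Cα S) | COc1ccc(C2=Cc3cc(OC)cc4c3[C@H](c3cc(OC)c(C(=O)c5cc(OC)cc(OC)c5)c(O)c32)[C@@H](c2ccc(OC)cc2)O4)cc1
F6 | step 26 | hydrazone of F5 | COc1ccc(C2=Cc3cc(OC)cc4c3[C@H](c3cc(OC)c(C(=NN)c5cc(OC)cc(OC)c5)c(O)c32)[C@@H](c2ccc(OC)cc2)O4)cc1
F7 | step 26 | c5 4-methoxybenzyl ether of hydrazone F6 | COc1ccc(C2=Cc3cc(OC)cc4c3[C@H](c3cc(OC)c(C(=NN)c5cc(OC)cc(OC)c5)c(OCc5ccc(OC)cc5)c32)[C@@H](c2ccc(OC)cc2)O4)cc1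
F8 | step 26 | c4 diazo(3,5-dimethoxyphenyl)methyl c5 4-methoxybenzyl ether | COc1ccc(C2=Cc3cc(OC)cc4c3[C@H](c3cc(OC)c(C(=[N+]=[N-])c5cc(OC)cc(OC)c5)c(OCc5ccc(OC)cc5)c32)[C@@H](c2ccc(OC)cc2)O4)cc1
F9 | step 26 | heptamethyl ether with cis ring C dihydrofuran (C5 S, Cα S, Cβ S, Cγ R) | COc1ccc(C2=Cc3cc(OC)cc4c3[C@H](c3cc(OC)c5c(c32)O[C@H](c2ccc(OC)cc2)[C@@H]5c2cc(OC)cc(OC)c2)[C@@H](c2ccc(OC)cc2)O4)cc1
F10 | step 13 | 2-thioxopyridin-1(2H)-yl ester of acid 19 (Barton ester, racemic) | S=C1C=CC=CN1OC(=O)C1C(c2ccc(OC)cc2)c2c(OCc3ccccc3)cc(OC)cc2C(=O)c2c(OC)cc(OC)cc21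
F11 | step 13 | 9-(benzyloxy)-2,4,7-trimethoxy-10-(4-methoxyphenyl)-11-(phenylselanyl)-10,11-dihydro-5H-dibenzo[a,d][7]annulen-5-one (racemic) | c1ccccc1[Se]C1C(c2ccc(OC)cc2)c2c(OCc3ccccc3)cc(OC)cc2C(=O)c2c(OC)cc(OC)cc21
F12 | step 13 | selenoxide of F11 | c1ccccc1[Se](=O)C1C(c2ccc(OC)cc2)c2c(OCc3ccccc3)cc(OC)cc2C(=O)c2c(OC)cc(OC)cc21
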